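**Plan**
- Retrosynthetic cuts, in order: the O–CH3 bond at O7, then the aryl–acyl bond C8–C1', with C1' reconnected to O7 as an aryl ester. The C7 oxygen thus serves as a tether that ends up in the target. Next come that O7–C1' ester bond and finally the enol O–acyl bond of the isovalerate.
- Forward: both coumarin rings are bought as umbelliferone. The side chain is finished first: α-ketoisovalerate, benzyl ester, enol isovalerate (C2'=C3' set here), free acid. It is hung on O7, moved from O7 to C8 by light, and the freed 7-OH is methylated last.
- Enabling feature: C8 of the benzene ring lies ortho to O7 and next to the fusion carbon C8a, between O7 and O1. The para carbon C4a is quaternary. C8 is the carbon to which Claisen, thermal Fries, Duff and iodination reactions of 7-oxygenated coumarins are directed, so an acyl radical released from O7 inside a solvent cage should recombine there.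
- The shift delivers the complete acyl chain at the ketone oxidation level, enol ester included, without acid, base or metal.
- Stereochemistry: none to set (see remark).

Key step: step 5

Remark: the target has no stereocentre, and C3' of its only acyclic C=C carries two identical methyl groups. It is therefore achiral and has no E/Z isomer. The route makes this single compound.

**Step 1**
Reactants: 1 sodium 3-methyl-2-oxobutanoate
Product: 2 benzyl 3-methyl-2-oxobutanoate
Conditions: BnBr, DMF, rt
Reagents that add atoms: benzyl bromide, BrCc1ccccc1
Why: SN2 O-alkylation of the carboxylate in a dipolar aprotic solvent leaves the ketone untouched and installs an ester that survives the acid of step 2 and leaves under neutral hydrogenolysis.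

**Step 2**
Reactants: 2 benzyl 3-methyl-2-oxobutanoate; 3 3-methylbutanoic (isovaleric) anhydride
Product: 4 benzyl 3-methyl-2-[(3-methylbutanoyl)oxy]but-2-enoate
Conditions: 3 (2.5 equiv), TsOH·H2O (cat.), toluene, reflux
Reagents that add atoms: none
Why: Acid-catalysed enol esterification of an α-keto ester with a carboxylic anhydride should work because C3–H is the only enolisable hydrogen, the enol is stabilised by conjugation with the ester, the acyl-transfer potential of the anhydride drives O-acylation, and the two methyl groups on C3 exclude E/Z isomers.

**Step 3**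
Reactants: 4 benzyl 3-methyl-2-[(3-methylbutanoyl)oxy]but-2-enoate
Product: 5 3-methyl-2-[(3-methylbutanoyl)oxy]but-2-enoic acid
Conditions: H2 (1 atm), 10% Pd/C, EtOAc, rt, stopped after one equivalent of H2
Reagents that add atoms: none
Why: Catalytic hydrogenolysis of a benzyl ester on Pd/C at 1 atm should be much faster than hydrogenation of the tetrasubstituted, ester-conjugated C=C, and the neutral medium spares the enol ester.

**Step 4**
Reactants: 5 3-methyl-2-[(3-methylbutanoyl)oxy]but-2-enoic acid; 6 umbelliferone (7-hydroxy-2H-chromen-2-one)
Product: 8 2-oxo-2H-chromen-7-yl 3-methyl-2-[(3-methylbutanoyl)oxy]but-2-enoate, via acid chloride 7 (not isolated)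
Conditions: (COCl)2, DMF (cat.), CH2Cl2, 0 °C to rt, evaporate; then 6, pyridine (3 equiv), THF, 0 °C
Reagents that add atoms: oxalyl chloride, O=C(Cl)C(=O)Cl (supplies the Cl of 7 only; no atom of it stays in 8)
Why: Acid chloride formation under chloroiminium catalysis followed by Einhorn-type O-acylation of the acidic phenol should work because the weak base pyridine avoids γ-deprotonation of 7 to a vinylketene (deconjugation) and the acid chloride far outcompetes the enol ester as acyl donor.

**Step 5**
Reactants: 8 2-oxo-2H-chromen-7-yl 3-methyl-2-[(3-methylbutanoyl)oxy]but-2-enoate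
Product: 10 7-hydroxy-8-{3-methyl-2-[(3-methylbutanoyl)oxy]but-2-enoyl}-2H-chromen-2-one, via dienone 9 (not isolated)
Conditions: hν (300–313 nm, Pyrex-filtered medium-pressure Hg lamp, FEP-tube flow reactor), degassed MeCN (ca. 3 mM), 20 °C
Reagents that add atoms: none
Why: Light of 300–313 nm is absorbed by the 7-acyloxycoumarin chromophore of 8 but not by the α-acyloxyacrylate unit, and the singlet excited state cleaves the O7–C1' bond homolytically to a solvent-caged pair of 7-coumarinyloxyl radical and alkenoyl radical, which recombine at C8 to dienone 9, whose prototropic shift restores the benzene ring and gives 10 (photo-Fries rearrangement). The closest known reactions are the photo-Fries rearrangements of aryl 3-methylbut-2-enoates to o-hydroxyaryl 3-methylbut-2-enyl ketones and of 2-naphthyl esters to 1-acyl-2-naphthols. No ring is closed and no stereocentre remains, since the sp3 C8 of 9 is transient and is lost on tautomerisation. The step needs C8 over C6: the para carbon C4a is blocked, and of the two ortho carbons C8, next to the fusion carbon C8a, corresponds to C1 of a 2-naphthyl system and is the site that Claisen, thermal Fries, Duff and iodination reactions of 7-oxygenated coumarins all choose. Chemoselectivity rests on the neutral, reagent-free medium (lactone and enol ester untouched), on the reluctance of an alkenoyl radical to lose CO to a vinyl radical, on high dilution against [2+2] dimerisation at C3=C4, and on rapid excited-state proton transfer in the hydrogen-bonded o-hydroxyaryl ketone 10, which should shield the product from further photolysis.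

**Step 6**
Reactants: 10 7-hydroxy-8-{3-methyl-2-[(3-methylbutanoyl)oxy]but-2-enoyl}-2H-chromen-2-one
Product: 11 exotimarin H
Conditions: MeOH (1.5 equiv), PPh3, DIAD, THF, 0 °C to rt
Reagents that add atoms: methanol, CO
Why: In this Mitsunobu etherification the acidic chelated phenol protonates the PPh3–DIAD betaine and its anion is methylated within the ion pair by MeO–PPh3+, so no long-lived free phenoxide should be present to add to C3' of the enone (pyranone closure) or to attack the isovalerate, and the lactone and enol ester stay intact in the near-neutral medium.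

**Compound list**
1 | sodium 3-methyl-2-oxobutanoate | CC(C)C(=O)C(=O)[O-].[Na+] | starting material
2 | benzyl 3-methyl-2-oxobutanoate | CC(C)C(=O)C(=O)OCc1ccccc1 | intermediate
3 | 3-methylbutanoic (isovaleric) anhydride | CC(C)CC(=O)OC(=O)CC(C)C | starting material
4 | benzyl 3-methyl-2-[(3-methylbutanoyl)oxy]but-2-enoate | CC(C)CC(=O)OC(=C(C)C)C(=O)OCc1ccccc1 | intermediate
5 | 3-methyl-2-[(3-methylbutanoyl)oxy]but-2-enoic acid | CC(C)CC(=O)OC(=C(C)C)C(=O)O | intermediate
6 | umbelliferone (7-hydroxy-2H-chromen-2-one) | Oc1ccc2ccc(=O)oc2c1 | starting material
7 | 3-methyl-2-[(3-methylbutanoyl)oxy]but-2-enoyl chloride (not isolated) | CC(C)CC(=O)OC(=C(C)C)C(=O)Cl | intermediate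
8 | 2-oxo-2H-chromen-7-yl 3-methyl-2-[(3-methylbutanoyl)oxy]but-2-enoate | CC(C)CC(=O)OC(=C(C)C)C(=O)Oc1ccc2ccc(=O)oc2c1 | intermediate
9 | 8-acyl-8H-chromene-2,7-dione, the cyclohexadienone tautomer of 10 (not isolated; C8 transient, racemic) | O=C1C=CC2=C(OC(=O)C=C2)C1C(=O)C(OC(=O)CC(C)C)=C(C)C | intermediate
10 | 7-hydroxy-8-{3-methyl-2-[(3-methylbutanoyl)oxy]but-2-enoyl}-2H-chromen-2-one | Oc1ccc2ccc(=O)oc2c1C(=O)C(OC(=O)CC(C)C)=C(C)C | intermediate
11 | exotimarin H, 1-(7-methoxy-2-oxo-2H-chromen-8-yl)-3-methyl-1-oxobut-2-en-2-yl 3-methylbutanoate (achiral) | COc1ccc2ccc(=O)oc2c1C(=O)C(OC(=O)CC(C)C)=C(C)C | target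

**Total step count:** 6
**Longest linear sequence:** 6 (1 → 2 → 4 → 5 → 8 → 10 → 11)

**Steps most likely to fail**

**Step 5.**
- Several processes may compete. The coumarin excited state may decay without radiation before the O7–C1' bond breaks. The radicals may escape the solvent cage, which loses the acyl group. Recombination may occur at C6 instead of C8. Photodimerisation across C3=C4 is also possible.
- The fallback sets out from 6, uses 7 made from 5 as in step 4, and comes back at 11, so it also replaces step 6.
- Electrophilic iodination of 6 with I2/KI in aqueous ammonia, which is C8-selective, would give 7-hydroxy-8-iodo-2H-chromen-2-one F1.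
- MeI/K2CO3 in acetone would give 8-iodo-7-methoxy-2H-chromen-2-one F2.
- LiCl-promoted insertion of zinc dust in THF would give (7-methoxy-2-oxo-2H-chromen-8-yl)zinc iodide F3, an organometal mild enough for the lactone.
- Pd(0)-catalysed Negishi acylation of F3 with acid chloride 7 would form the same C8–C1' bond and give 11.

**Step 6.**
- The phenolate character that develops during activation may lead to conjugate addition to C3' with closure of a pyranone ring. It may also shift the isovaleryl group from the enol oxygen to O7 before the methyl group is transferred.
- The fallback sets out from 10 and comes back at 11. It removes the Michael acceptor before the methylation and rebuilds it afterwards.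
- K2CO3 in MeOH at 0 °C would cleave the activated enol ester to 1-(7-hydroxy-2-oxo-2H-chromen-8-yl)-3-methylbutane-1,2-dione F4.
- MeI/K2CO3 in acetone would give 1-(7-methoxy-2-oxo-2H-chromen-8-yl)-3-methylbutane-1,2-dione F5, whose only enolisable hydrogen is the isopropyl C–H.
- Enol esterification of F5 with 3 and catalytic TsOH in refluxing toluene, the reaction type of step 2, would give 11.

**Step 2.**
- Enolisation of the hindered isopropyl ketone may be sluggish, so conversion stalls, or addition of the anhydride across the ketone may compete.
- The fallback sets out from 3 and comes back at 5, replacing steps 1–3. It builds the α-acyloxy enoyl unit by rearrangement instead of enolisation.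
- Acylation of commercial 2-methylbut-3-yn-2-ol with 3 (Et3N, DMAP, CH2Cl2) would give 2-methylbut-3-yn-2-yl 3-methylbutanoate F6.
- Gold(I)-catalysed 1,2-acyloxy migration to the vinyl gold carbenoid, followed by its oxidation with diphenyl sulfoxide, would give 3-methyl-1-oxobut-2-en-2-yl 3-methylbutanoate F7.
- Pinnick oxidation of F7 (NaClO2, NaH2PO4, 2-methylbut-2-ene, t-BuOH–H2O) would give 5.

**Further compounds**
F1 | step 5 | 7-hydroxy-8-iodo-2H-chromen-2-one | Oc1ccc2ccc(=O)oc2c1I
F2 | step 5 | 8-iodo-7-methoxy-2H-chromen-2-one | COc1ccc2ccc(=O)oc2c1I
F3 | step 5 | (7-methoxy-2-oxo-2H-chromen-8-yl)zinc iodide | COc1ccc2ccc(=O)oc2c1[Zn]I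
F4 | step 6 | 1-(7-hydroxy-2-oxo-2H-chromen-8-yl)-3-methylbutane-1,2-dione | Oc1ccc2ccc(=O)oc2c1C(=O)C(=O)C(C)C
F5 | step 6 | 1-(7-methoxy-2-oxo-2H-chromen-8-yl)-3-methylbutane-1,2-dione | COc1ccc2ccc(=O)oc2c1C(=O)C(=O)C(C)C
F6 | step 2 | 2-methylbut-3-yn-2-yl 3-methylbutanoate | C#CC(C)(C)OC(=O)CC(C)C
F7 | step 2 | 3-methyl-1-oxobut-2-en-2-yl 3-methylbutanoate | O=CC(OC(=O)CC(C)C)=C(C)C
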